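**Retrosynthetic overview**
- Target ⇐ tetra-O-benzyl 2H-chromene ketal by one hydrogenation (four benzyl ethers off, chromene C3=C4 saturated); the flavan C3–C4 unit is carried at the alkyne/alkene oxidation level until then.
- Key step: in one flask, Au(I) closes the pyran ring by joining the terminal alkyne carbon (future flavan C4) to the arene C–H carbon (future C4a), and a chiral Brønsted acid closes the chromanone ring by adding an A-ring phenol to benzofuran C2, which creates the ketal carbon and its neighbour.
- Enabling feature: flavan C4a (benzofuran C5) is the only free carbon ortho to the ether oxygen O1, because the other ortho carbon (C8) is the furan ring-fusion carbon; it is ortho to two ring oxygens and para to the furan oxygen. The benzofuran O–C2=C3–C=O unit is a vinylogous ester carrying a 2,6-dihydroxyphenyl ketone placed for 6-endo attack.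
- The aryl propargyl ether comes from a benzofuran-4-ol and a racemic propargylic acetate by Cu-catalysed enantioselective etherification (sets flavan C2). The benzofuranol comes from a four-component union of an iodoresorcinol, an aryl alkyne, an aryl iodide and CO; both phloroglucinol rings derive from one iodide.
- Ring order: furan (step 4), then pyran and chromanone/ketal together (step 9).

Key step: step 9

Assumption: compounds 1, 6 and 9 are taken as commercial, and the hand of the pybox ligand (step 7) and of the chiral acid (step 9) is the one that gives the stated descriptors; the sense of induction on these substrates is not predicted here.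

**Route**

Step 1
Reactants: 1 5-(benzyloxy)benzene-1,3-diol
Product: 2 1-(benzyloxy)-3,5-bis(methoxymethoxy)benzene
Conditions: MOMCl, iPr2NEt, CH2Cl2, 0 °C to rt
Reagents that add atoms: chloromethyl methyl ether, COCCl
Why: Williamson-type O-alkylation of both phenols gives the bis-MOM ether whose two acetal oxygens direct the metalation of step 2.

Step 2
Reactants: 2 1-(benzyloxy)-3,5-bis(methoxymethoxy)benzene
Product: 4 5-(benzyloxy)-2-iodo-1,3-bis(methoxymethoxy)benzene, via aryllithium 3 (not isolated)
Conditions: n-BuLi, THF, 0 °C; then I2, −78 °C to rt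
Reagents that add atoms: iodine, II
Why: Directed ortho-metalation removes the proton between the two MOM ethers by cooperative coordination (in preference to the positions next to the benzyl ether), and iodine traps the aryllithium at the carbon that later carries the alkyne or the carbonyl group.

Step 3
Reactants: 4 5-(benzyloxy)-2-iodo-1,3-bis(methoxymethoxy)benzene (part of the batch)
Product: 5 5-(benzyloxy)-2-iodobenzene-1,3-diol
Conditions: HCl (cat.), MeOH, 40 °C
Reagents that add atoms: none
Why: Acid-catalysed acetal exchange with methanol removes both MOM groups and leaves the aryl iodide and benzyl ether intact, giving a symmetric iodoresorcinol with two equivalent hydroxyls.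

Step 4
Reactants: 5 5-(benzyloxy)-2-iodobenzene-1,3-diol; 6 1-(benzyloxy)-4-ethynylbenzene; 4 5-(benzyloxy)-2-iodo-1,3-bis(methoxymethoxy)benzene
Product: 8 [4-(benzyloxy)-2,6-bis(methoxymethoxy)phenyl]{6-(benzyloxy)-2-[4-(benzyloxy)phenyl]-4-hydroxy-1-benzofuran-3-yl}methanone, via magnesium alkynylresorcinolate 7 (not isolated)
Conditions: MeMgCl (3.1 equiv), Pd(PPh3)2Cl2 (5 mol%), THF, 65 °C; then 4, CO (1 atm), DMSO, 90 °C; aq. NH4Cl
Reagents that add atoms: carbon monoxide, [C-]#[O+]
Why: Known multicomponent benzofuran synthesis: Pd-catalysed coupling of the magnesium acetylide of 6 with the aryl iodide gives the magnesium o-alkynylphenoxide 7 (Sonogashira-type), and the aroyl–Pd(II) species from 4 and CO then triggers anti-oxypalladation and reductive elimination (carbonylative heteroannulation), which fixes the 2-aryl-3-aroyl pattern and leaves the second, equivalent phenoxide as the free 4-OH.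

Step 5
Reactants: 9 4-(benzyloxy)benzaldehyde
Product: 10 rac-1-[4-(benzyloxy)phenyl]prop-2-yn-1-ol
Conditions: HC≡CMgBr, THF, 0 °C; aq. NH4Cl
Reagents that add atoms: ethynylmagnesium bromide, C#C[Mg]Br
Why: Grignard 1,2-addition to the aldehyde gives the racemic propargylic alcohol, which is sufficient because step 7 is stereoconvergent.

Step 6
Reactants: 10 rac-1-[4-(benzyloxy)phenyl]prop-2-yn-1-ol
Product: 11 rac-1-[4-(benzyloxy)phenyl]prop-2-yn-1-yl acetate
Conditions: Ac2O, Et3N, DMAP (cat.), CH2Cl2, 0 °C
Reagents that add atoms: acetic anhydride, CC(=O)OC(C)=O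
Why: DMAP-catalysed acetylation installs the leaving group needed to form the copper allenylidene.

Step 7
Reactants: 8 the benzofuran-4-ol ketone; 11 rac-1-[4-(benzyloxy)phenyl]prop-2-yn-1-yl acetate
Product: 12 [4-(benzyloxy)-2,6-bis(methoxymethoxy)phenyl][6-(benzyloxy)-2-[4-(benzyloxy)phenyl]-4-{[(1R)-1-[4-(benzyloxy)phenyl]prop-2-yn-1-yl]oxy}-1-benzofuran-3-yl]methanone
Conditions: Cu(OTf)2 (5 mol%), chiral pybox ligand (10 mol%), iPr2NEt, MeOH, −20 °C
Reagents that add atoms: none
Why: Cu-catalysed enantioselective propargylic etherification: either enantiomer of 11 ionises to the same Cu–allenylidene, and the phenoxide of 8 (its only free OH) attacks the γ-carbon on the face left open by the pybox ligand, so the (R) centre that becomes flavan C2 is set by the catalyst.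

Step 8
Reactants: 12 the (R)-propargyl ether with two MOM groups
Product: 14 [4-(benzyloxy)-2,6-dihydroxyphenyl][6-(benzyloxy)-2-[4-(benzyloxy)phenyl]-4-{[(1R)-1-[4-(benzyloxy)phenyl]prop-2-yn-1-yl]oxy}-1-benzofuran-3-yl]methanone, via bis(trimethylsilyl) ether 13 (not isolated)
Conditions: TMSOTf, 2,2'-bipyridyl, CH2Cl2, 0 °C to rt; then H2O
Reagents that add atoms: none
Why: Silyl triflate/bipyridyl cleavage of aromatic MOM ethers (the N-silylpyridinium salt activates the acetal oxygen and the aryl silyl ethers 13 hydrolyse on work-up) is non-protic, so the ionisable propargylic aryl ether, the terminal alkyne and the benzyl ethers should survive.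

Step 9
Reactants: 14 the (R)-propargyl ether with free 2,6-dihydroxybenzoyl group
Product: 16 tetra-O-benzyl-3,4-didehydro-17: cis-fused chromanone/dihydrobenzofuran ketal on a 2H-chromene (ketal C: S; adjacent CH: S; chromene C2: R), via chromene diol 15 (not isolated)
Conditions: [JohnPhosAu(NCMe)]SbF6 (3 mol%), TRIP-type chiral BINOL phosphoric acid (10 mol%), 4 Å MS, CH2Cl2–toluene, 0 °C then −20 °C
Reagents that add atoms: none
Why: Proposed new method: the cationic JohnPhos–Au(I) π-complex of the terminal alkyne is attacked by benzofuran C5 (the future flavan C4a) and protodeauration gives 2H-chromene 15, after which the chiral phosphoric acid, hydrogen-bonded to the ketone and to one of the two equivalent A-ring hydroxyls, delivers that phenol oxygen to benzofuran C2 (β-carbon of the vinylogous ester O–C2=C3–C=O) and the resulting enol is protonated at C3. The gold half is the known Au(I)-catalysed hydroarylation of aryl propargyl ethers to 2H-chromenes; the acid half is closest to chiral-acid or bifunctional-catalyst oxa-Michael closure of 2'-hydroxychalcones to flavanones and to confined-acid asymmetric ketalisation of enol ethers, combined as in Au/phosphoric acid relay catalysis, and what is new is the catalyst-controlled, dearomatising addition to a 3-aroylbenzofuran. Two rings close: the pyran ring 6-endo-dig through the new C4–C4a bond, and the chromanone ring 6-endo-trig through the new O–C2 bond, which turns the furan into the dihydrofuran of the ketal. The ketal carbon is set by the acid, which decides the face of C2 that is attacked; C3 follows because this 5/6 ketal can only be cis-fused, so the proton must enter trans to the new C–O bond; the flavan C2 centre from step 7 is kept because its C–O and C–H bonds are not broken. The gold step needs no directing group, since the second carbon ortho to the ether oxygen is the ring-fusion carbon C3a and the free one is ortho to two oxygens and para to the furan oxygen, and 6-endo over 5-exo is the normal outcome for a terminal alkyne on such an arene with a bulky biarylphosphine ligand. The ketal closure must stay under kinetic control (low temperature, weak acid, apolar solvent), and the second A-ring hydroxyl, which stays chelated to the new chromanone carbonyl, is counted on to make the closure favourable.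

Step 10
Reactants: 16 the tetrabenzyl chromene ketal
Product: 17 CNP0179743.1 (target)
Conditions: H2 (1 atm), Pd/C, THF–EtOAc, rt
Reagents that add atoms: none
Why: Heterogeneous hydrogenation saturates the chromene C3=C4 bond, returning the former alkyne carbons to CH2–CH2, and hydrogenolyses the four benzyl ethers under neutral conditions that should not open the acid- and base-sensitive ketal or reduce the chelated aryl ketone; no stereocentre is formed or touched.

**Compound list**
1 | 5-(benzyloxy)benzene-1,3-diol | Oc1cc(O)cc(OCc2ccccc2)c1 | starting material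
2 | 1-(benzyloxy)-3,5-bis(methoxymethoxy)benzene | COCOc1cc(OCOC)cc(OCc2ccccc2)c1 | intermediate
3 | [4-(benzyloxy)-2,6-bis(methoxymethoxy)phenyl]lithium (not isolated) | [Li]c1c(OCOC)cc(OCc2ccccc2)cc1OCOC | intermediate
4 | 5-(benzyloxy)-2-iodo-1,3-bis(methoxymethoxy)benzene | COCOc1cc(OCc2ccccc2)cc(OCOC)c1I | intermediate
5 | 5-(benzyloxy)-2-iodobenzene-1,3-diol | Oc1cc(OCc2ccccc2)cc(O)c1I | intermediate
6 | 1-(benzyloxy)-4-ethynylbenzene | C#Cc1ccc(OCc2ccccc2)cc1 | starting material
7 | bis(chloromagnesium) 5-(benzyloxy)-2-{[4-(benzyloxy)phenyl]ethynyl}benzene-1,3-diolate (not isolated) | Cl[Mg]Oc1cc(OCc2ccccc2)cc(O[Mg]Cl)c1C#Cc1ccc(OCc2ccccc2)cc1 | intermediate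
8 | [4-(benzyloxy)-2,6-bis(methoxymethoxy)phenyl]{6-(benzyloxy)-2-[4-(benzyloxy)phenyl]-4-hydroxy-1-benzofuran-3-yl}methanone | O=C(c1c(OCOC)cc(OCc2ccccc2)cc1OCOC)c1c(-c2ccc(OCc3ccccc3)cc2)oc2cc(OCc3ccccc3)cc(O)c12 | intermediate
9 | 4-(benzyloxy)benzaldehyde | O=Cc1ccc(OCc2ccccc2)cc1 | starting material
10 | rac-1-[4-(benzyloxy)phenyl]prop-2-yn-1-ol | OC(C#C)c1ccc(OCc2ccccc2)cc1 | intermediate
11 | rac-1-[4-(benzyloxy)phenyl]prop-2-yn-1-yl acetate | CC(=O)OC(C#C)c1ccc(OCc2ccccc2)cc1 | intermediate
12 | [4-(benzyloxy)-2,6-bis(methoxymethoxy)phenyl][6-(benzyloxy)-2-[4-(benzyloxy)phenyl]-4-{[(1R)-1-[4-(benzyloxy)phenyl]prop-2-yn-1-yl]oxy}-1-benzofuran-3-yl]methanone | O=C(c1c(OCOC)cc(OCc2ccccc2)cc1OCOC)c1c(-c2ccc(OCc3ccccc3)cc2)oc2cc(OCc3ccccc3)cc(O[C@@H](c3ccc(OCc4ccccc4)cc3)C#C)c12 | intermediate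
13 | bis(trimethylsilyl) ether of 14 (not isolated) | O=C(c1c(O[Si](C)(C)C)cc(OCc2ccccc2)cc1O[Si](C)(C)C)c1c(-c2ccc(OCc3ccccc3)cc2)oc2cc(OCc3ccccc3)cc(O[C@@H](c3ccc(OCc4ccccc4)cc3)C#C)c12 | intermediate
14 | [4-(benzyloxy)-2,6-dihydroxyphenyl][6-(benzyloxy)-2-[4-(benzyloxy)phenyl]-4-{[(1R)-1-[4-(benzyloxy)phenyl]prop-2-yn-1-yl]oxy}-1-benzofuran-3-yl]methanone | O=C(c1c(O)cc(OCc2ccccc2)cc1O)c1c(-c2ccc(OCc3ccccc3)cc2)oc2cc(OCc3ccccc3)cc(O[C@@H](c3ccc(OCc4ccccc4)cc3)C#C)c12 | intermediate
15 | [4-(benzyloxy)-2,6-dihydroxyphenyl]{(2R)-5-(benzyloxy)-2,8-bis[4-(benzyloxy)phenyl]-2H-furo[2,3-h]chromen-9-yl}methanone (not isolated) | O=C(c1c(O)cc(OCc2ccccc2)cc1O)c1c(-c2ccc(OCc3ccccc3)cc2)oc2cc(OCc3ccccc3)c3C=C[C@H](c4ccc(OCc5ccccc5)cc4)Oc3c12 | intermediate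
16 | tetra-O-benzyl-3,4-didehydro-17: cis-fused chromanone/dihydrobenzofuran ketal on a 2H-chromene; benzyl ethers at chromanone O7, chromene O5 and both 4-oxyphenyl groups; free OH at chromanone C5 (ketal C: S; adjacent CH: S; chromene C2: R) | O=C1c2c(O)cc(OCc3ccccc3)cc2O[C@@]2(c3ccc(OCc4ccccc4)cc3)Oc3cc(OCc4ccccc4)c4c(c3[C@@H]12)O[C@@H](c1ccc(OCc3ccccc3)cc1)C=C4 | intermediate
17 | CNP0179743.1: (2R)-5-hydroxy-2-(4-hydroxyphenyl)flavan whose O7 and C8 are joined through a dihydrofuran ring to C2 and C3 of 5,7-dihydroxy-2-(4-hydroxyphenyl)chroman-4-one (ketal C2: S; C3: S; cis-fused) | O=C1c2c(O)cc(O)cc2O[C@@]2(c3ccc(O)cc3)Oc3cc(O)c4c(c3[C@@H]12)O[C@@H](c1ccc(O)cc1)CC4 | target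

Total steps: 10. Longest linear sequence: 8 (steps 1, 2, 3, 4, 7, 8, 9, 10).

**Steps most likely to fail**

1. Step 9 (Proposed new method). The ketal closure may not stay under kinetic control. Adding the phenol to benzofuran C2 costs the furan aromaticity, so the closure may be reversible or uphill and the product may re-open through its enol or through ionisation of a ketal C–O bond. The acid may fail to discriminate the two faces of C2 (the remote chromene centre cannot), an uncatalysed background closure of the 2,6-dihydroxy ketone would erode selectivity, and the acid/gold pair could ionise the allylic, benzylic C2–O bond of the chromene. Fallback with known chemistry, setting out from 14 and returning at 16: 14 is cyclised with the gold catalyst alone and chromene 15 is isolated. 15 is then closed without a chiral catalyst under chalcone–flavanone isomerisation conditions (NaOAc, EtOH, 50 °C), which should give 16 together with the ketal epimer of 16 F1 ((R,R)-ketal, same (R)-chromene centre). The two are diastereomers and are separated by chromatography; F1 is re-opened to 15 with DBU (retro-oxa-Michael) and put through the closure again.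

2. Step 7. The electron-rich benzofuran may be C-propargylated (Friedel–Crafts attack of C5 or C7 on the allenylidene) instead of O-alkylated, the hindered and hydrogen-bonded 4-OH may react slowly, and uncatalysed ionisation of the p-alkoxybenzylic acetate would lower the enantiomeric purity. Fallback, setting out from 10 and 8 and returning at 12: racemic 10 is resolved by lipase-catalysed acylation (Candida antarctica lipase B, vinyl acetate, MTBE). By the usual enantiopreference of this lipase for secondary carbinols the (R)-alcohol should be acylated, leaving (S)-1-[4-(benzyloxy)phenyl]prop-2-yn-1-ol F2. Mitsunobu coupling of F2 with phenol 8 (PPh3, DIAD, toluene, 0 °C) forms the ether with inversion and gives 12.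

3. Step 4. Oxidative addition and CO insertion with the di-ortho-substituted, electron-rich iodide 4 may be slow, so the magnesium alkynylphenoxide may cyclise without acyl transfer (3-unsubstituted benzofuran) or the free phenoxide may be O-acylated. Fallback without CO and without an o-alkynylphenol, setting out from 2 (through 3), 6 and 5 and returning at 8: aryllithium 3 is quenched with DMF to give 4-(benzyloxy)-2,6-bis(methoxymethoxy)benzaldehyde F3. Alkyne 6 is deprotonated with n-BuLi to {[4-(benzyloxy)phenyl]ethynyl}lithium F4, which adds to F3 to give the propargylic alcohol F5; MnO2 oxidises F5 to the ynone F6. One hydroxyl of iodoresorcinol 5 adds to F6 (K2CO3 cat., MeCN, rt) to give the β-aryloxy enone F7, and an intramolecular Heck cyclisation (Pd(OAc)2, PPh3, Ag2CO3, DMF, 100 °C) joins the iodide-bearing carbon to the enone α-carbon and closes the furan to 8.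

Further compounds
F1 | step 9 | ketal epimer of 16 (ketal C: R; adjacent CH: R; chromene C2: R) | O=C1c2c(O)cc(OCc3ccccc3)cc2O[C@]2(c3ccc(OCc4ccccc4)cc3)Oc3cc(OCc4ccccc4)c4c(c3[C@H]12)O[C@@H](c1ccc(OCc3ccccc3)cc1)C=C4
F2 | step 7 | (S)-1-[4-(benzyloxy)phenyl]prop-2-yn-1-ol | O[C@H](c1ccc(OCc2ccccc2)cc1)C#C
F3 | step 4 | 4-(benzyloxy)-2,6-bis(methoxymethoxy)benzaldehyde | COCOc1cc(OCc2ccccc2)cc(OCOC)c1C=O
F4 | step 4 | {[4-(benzyloxy)phenyl]ethynyl}lithium | [Li]C#Cc1ccc(OCc2ccccc2)cc1
F5 | step 4 | rac-1-[4-(benzyloxy)-2,6-bis(methoxymethoxy)phenyl]-3-[4-(benzyloxy)phenyl]prop-2-yn-1-ol | COCOc1cc(OCc2ccccc2)cc(OCOC)c1C(O)C#Cc1ccc(OCc2ccccc2)cc1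
F6 | step 4 | 1-[4-(benzyloxy)-2,6-bis(methoxymethoxy)phenyl]-3-[4-(benzyloxy)phenyl]prop-2-yn-1-one | COCOc1cc(OCc2ccccc2)cc(OCOC)c1C(=O)C#Cc1ccc(OCc2ccccc2)cc1
F7 | step 4 | 3-[5-(benzyloxy)-3-hydroxy-2-iodophenoxy]-1-[4-(benzyloxy)-2,6-bis(methoxymethoxy)phenyl]-3-[4-(benzyloxy)phenyl]prop-2-en-1-one (E/Z mixture) | COCOc1cc(OCc2ccccc2)cc(OCOC)c1C(=O)C=C(Oc1cc(OCc2ccccc2)cc(O)c1I)c1ccc(OCc2ccccc2)cc1
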